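## Structural features

The target is a spiro[4.5]decene: a cyclopentane (C7–C11) and a cyclohexene (C11–C16, C13=C14) share the quaternary carbon C11. C10 (methyl), C11 and C7 are three contiguous stereocentres on the five-membered ring. C7 carries a side chain whose first carbon C6 is a fourth, methyl-bearing stereocentre, and C15 is a fifth: an allylic carbinol esterified with 3-phenylpropanoic acid, its oxygen pointing to the C7 side of the cyclohexene. The chain ends in a (Z)-γ-alkylidene-α-methylbutenolide (C1–C5), an enol lactone that does not survive strong base, nucleophiles, hydride or hydrogenation; the allylic ester can ionise or be cleaved, and C6 is epimerisable while C5 is a carbonyl group. The difficulty is twofold: the spiro carbon C11 must tell two CH2 arms (C12 and C16) apart relative to the C10 methyl, and the hydrogen on C7 must end on the more crowded face, cis to C16 and to the C10 methyl. C10 and C11 are neighbours and C7 can be a carbonyl carbon, so C10, C11 and C7 are the β-carbon, α-carbon and carbonyl carbon of a 2-substituted cyclopent-2-enone. The key step uses exactly this: with the C16 arm already on C11, methyl is added to C10 and the C12 arm to C11 in one operation.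

## Logic of the disconnections

**34 ⇒ 30 + 31.** The C4=C5 double bond of the enol lactone is cut. The alkylidene butenolide is the most sensitive part, so it is formed last; the cut removes five carbons, the Z olefin and the lactone at once and leaves an aldehyde. The forward step must join C4 to C5 and eliminate without epimerising C6 of 30, and must end at the Z isomer.

**30 ⇒ 29 ⇒ 27 ⇒ 26.** C5 is taken back to the alcohol level, then the C5–O and C6–H bonds are cut (hydroboration), then the C6=C5 bond (methylenation). C6 becomes a carbonyl carbon, so its configuration is set late from the neighbouring C7 and the branched chain comes from an acetyl group. The demands are face-selective anti-Markovnikov hydroboration that leaves C13=C14 and the ester alone, and a methylenation that does not enolise C7.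

**26 ⇒ 25 ⇒ 24 ⇒ 23.** The C7–H and C8–H bonds are cut. The C7 hydrogen sits on the more hindered face, so it is delivered by a metal held by a hydroxyl group: the C6 ketone is reduced to a carbinol of chosen configuration and re-oxidised afterwards. This costs two redox steps and requires that the hydrogenation touch only the olefin next to the free hydroxyl.

**23 ⇒ 21 + 22 and 21 ⇒ 18 + 19.** The ester C–O bond and then the C6–C7 bond are cut. The acetyl unit arrives as the two-carbon stannane 19 on the C7 enol triflate. The ester is added after the palladium step, because an allylic ester could ionise on zerovalent palladium, and before the hydrogenation, so that C15 offers no free hydroxyl. The demand is coupling at a hindered alkenyl triflate next to a quaternary carbon.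

**18 ⇒ 17 ⇒ 16.** C15–H is cut (carbonyl reduction), then the C13=C14 double bond (metathesis). A ketone at C15 lets a catalyst set this remote centre, and the ring opens to two olefin arms on C11. The demands are reagent control over whatever bias the spiro centre has, and ring closure to a trisubstituted enone.

**16 ⇒ 14 + 15, and 14 ⇒ 12 ⇒ 11 ⇒ 9.** C14–C15 is cut (acyl substitution); the rest are functional-group changes on the C16 arm and at C7. Converting the C7 ketone into its enol triflate first serves two purposes: it protects C7 from the Grignard and hydride reagents, and it is the coupling handle used later. The demand is that the triflate survive acid, a Grignard reagent, ruthenium and borane.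

**9 ⇒ 5 + 6 + 7.** C10–CH3 and C11–C12 are cut together. This removes both stereocentres and leaves a flat enone; the C16 arm stays on the enone so that the order of introduction distinguishes C16 from C12. The tert-butyl ester is kept because it resists the Grignard reagent. The demands are enantioface selection at C10 by the catalyst, trans alkylation at C11, and no deprotonation of the C16 methylene.

**5 ⇒ 2 + 3 and 2 ⇒ 1.** The C11–C16 bond is cut (sp2–sp3 coupling), then C–I. Both fragments are commercial. The demand is that the zinc enolate couple faster than it adds to the ketone.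

## Other disconnections considered

**Alternative 1:** The cut is the C10–C11 bond, with the C10 methyl drawn from a vinyl group. The cyclopentane is closed last, onto the β-carbon of the 3-substituted cyclohex-2-enone A1, 3-[(2S,3R)-1-(tert-butyldimethylsilyloxy)-2-methylhept-6-en-3-yl]cyclohex-2-en-1-one, which already holds C6 and C7. Fe(acac)3 and PhSiH3 in ethanol would transfer a hydrogen atom to the terminal olefin carbon; the secondary C10 radical would add 5-exo-trig to C11, and reduction and protonation of the α-keto radical would give the spiro ketone A2.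
- In its favour: C6 and C7 are made by acyclic stereocontrol before any ring exists, so the delivery of hydrogen to the crowded face of C7 (steps 12 to 14 of the chosen plan) is not needed. On this point the alternative is the better one.
- A radical suits a quaternary centre and tolerates the silyl ether. Ring, C10 and C11 arise in one step, which equals the chosen key step in bonds and stereocentres formed.
- Against it: C10 and C11 would both be set by the conformation of a flexible chain relative to C7, with no reagent control. A methyl-substituted secondary radical usually closes with modest cis/trans preference, and which of C12 and C16 ends cis to the methyl depends on the enone face attacked.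
- In A2 the six-membered ring holds only the C15 ketone, so the C14 methyl, C13=C14 and the C15 carbinol would still have to be added, and enantiopure A1 needs its own asymmetric synthesis.
- Comparison: the chosen plan has firmer control of C10 and C11 (catalyst, then trans alkylation) and brings the six-ring carbons in with the right oxidation pattern; alternative 1 is cleaner at C6 and C7; in step count it is expected to be no shorter.

**Alternative 2:** The cut is C14–C15 in the cyclohexene. The aldehyde A3, 2-[(1S,2S)-1-[(2Z)-3-iodobut-2-en-1-yl]-2-methyl-5-oxocyclopentyl]acetaldehyde, carries the Z-alkenyl iodide on the C12 arm. CrCl2 with catalytic NiCl2 in DMF would turn the C–I bond into an alkenylchromium species that adds to the aldehyde and closes the ring to the allylic alcohol A4, 7-hydroxy-4,8-dimethylspiro[4.5]dec-8-en-1-one with C10, C11 and C15 as in the target.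
- In its favour: organochromium reagents add to aldehydes and leave ketones alone, so the C7 carbonyl needs no masking. This is better than the chosen plan, where the enol triflate has to take that role.
- The alkenyl iodide fixes the double-bond position and the C14 methyl, and no carbon is lost as ethene. One bond closes the ring, as in the metathesis: equal.
- Against it: C15 would depend only on 1,3-induction from the quaternary C11, which is unlikely to be decisive. An oxidation to the enone and a catalyst-controlled reduction would probably follow, as in steps 8 and 9 but one step longer.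
- The chromium salt is needed in excess and is toxic, and the iodoalkenyl arm needs a four-carbon electrophile in the key step or oxidative cleavage and Z-selective iodo-olefination of the allyl group.
- Comparison: the plans share the quaternary centre and differ in mechanism (polar 1,2-addition against olefin metathesis). The chosen one reaches the C15 ketone directly and sets C15 by reagent, at the price of a ruthenium catalyst and the triflate mask.

**Alternative 3:** The cut is C7–C11: the cyclopentane is closed by reductive coupling of two acceptor β-carbons in the enone–enoate A5, methyl (2E,6S)-6-(3-oxocyclohex-1-en-1-yl)hept-2-enoate. At a lead cathode at constant current (Et4NOTs, acetonitrile–water, dimethyl malonate as proton donor) the radical anion of one acceptor would add 5-exo to the other, and two protonations would give the spiro keto ester A6, methyl 2-(4-methyl-7-oxospiro[4.5]decan-1-yl)acetate.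
- In its favour: the reductant is the electrode, no metal reagent or protecting group is involved, the precursor has a single stereocentre (C10), and C7 is created with its hydrogen and its carbon chain in one step. In steps to the spiro skeleton and in the way C7–H arises it is better than the chosen plan.
- It equals the chosen plan in forming the quaternary centre together with a vicinal stereocentre through one C–C bond.
- Against it: C7 and C11 would be set only by the cyclisation geometry relative to C10, and hydrodimerisation and plain saturation of the enoate compete.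
- The C6 methyl is missing and would need enolate alkylation with acyclic stereocontrol (probably an auxiliary); C5 is at the ester level; the six-membered ring of A6 needs the same late C14 methyl, C13=C14 and C15 work as in alternative 1. A divided cell and a lead cathode are less common equipment.
- Comparison: the chosen plan is longer to the spiro ring but sets every centre by a catalyst or a defined neighbouring-group effect, and carries the right six-ring substitution from step 7 on.

Key step: step 3

Assumption: the ferrocenyl diphosphine in step 3 is used as whichever antipode gives the 10S series.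

Remark: locants C1 to C16 in names and text follow the target numbering (butenolide C1–C4, C5, C6, cyclopentane C7–C10, spiro C11, cyclohexene C12–C16). Compounds 5 and 9 were checked against the target (9 is 10S,11S) and needed no structural correction.

## Route

**Step 1**
Reactants: 1 cyclopent-2-en-1-one
Product: 2 2-iodocyclopent-2-en-1-one
Conditions: I2, pyridine, CH2Cl2, 0→23 °C
Reagents that add atoms: iodine, II
Why: α-Iodination of an enone by conjugate addition of pyridine, iodination of the enolate and loss of pyridine; C2 is the only position that this addition–elimination sequence can iodinate.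

**Step 2**
Reactants: 2 2-iodocyclopent-2-en-1-one; 3 tert-butyl bromoacetate
Product: 5 tert-butyl 2-(5-oxocyclopent-1-en-1-yl)acetate, via bromozinc enolate 4 (not isolated)
Conditions: 3, Zn (Me3SiCl-activated), THF, 23 °C; then 2, Pd2(dba)3 (2 mol %), XPhos (8 mol %), THF, 23→40 °C
Reagents that add atoms: none
Why: Negishi-type coupling of a Reformatsky reagent with an alkenyl iodide; oxidative addition of zerovalent palladium to the C–I bond of the α-iodoenone is fast, so coupling at C2 should outrun 1,2-addition of the zinc enolate to the ketone, and the tert-butyl ester prevents Claisen condensation.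

**Step 3**
Reactants: 5 tert-butyl 2-(5-oxocyclopent-1-en-1-yl)acetate; 6 methylmagnesium bromide; 7 allyl iodide
Product: 9 tert-butyl 2-[(1S,2S)-2-methyl-5-oxo-1-(prop-2-en-1-yl)cyclopentyl]acetate, via magnesium enolate 8 (not isolated)
Conditions: 6 (1.3 equiv), CuBr·SMe2 (5 mol %), 1-[2-(dicyclohexylphosphino)ferrocenyl]ethyldiphenylphosphine (6 mol %; usual Josiphos diastereomer, the enantiomer that gives 10S), t-BuOMe, −78 °C, slow addition of 5; then 7 (3 equiv), DMPU, −78→0 °C
Reagents that add atoms: none
Why: The monovalent copper–diphosphine complex and 6 form a chiral methylcuprate that π-binds the enone and transfers CH3 to the β-carbon C10 on one enantioface (through a trivalent copper intermediate and reductive elimination), leaving the magnesium enolate 8 with the C7=C11 enolate double bond fixed in position. The closest known reaction type is the copper-catalysed asymmetric conjugate addition of Grignard reagents to 2-substituted cyclopent-2-enones with alkylation of the intermediate enolate. DMPU and 7 then bring about SN2 C-allylation at C11; no ring is closed. C10 is controlled by the chiral copper complex, C11 by the new vicinal methyl group, which sends the allyl electrophile to the opposite face so that C12 ends trans and the existing C16 arm cis to the methyl. The step needs 1,4- over 1,2-addition (copper catalysis at −78 °C and slow addition of 5), survival of the ester (tert-butyl group) and no proton transfer from the acidic C16 methylene (low basicity of the cuprate, low temperature). C- over O-allylation follows from the soft iodide and the magnesium counter-ion, and the quaternary product cannot re-enolise at C11, so over-alkylation is limited to C8 and is slow in the cold.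

**Step 4**
Reactants: 9 tert-butyl 2-[(1S,2S)-2-methyl-5-oxo-1-(prop-2-en-1-yl)cyclopentyl]acetate
Product: 11 tert-butyl 2-[(1S,5S)-5-methyl-1-(prop-2-en-1-yl)-2-{[(trifluoromethyl)sulfonyl]oxy}cyclopent-2-en-1-yl]acetate, via potassium enolate 10 (not isolated)
Conditions: KN(SiMe3)2, THF, −78 °C; then PhNTf2, −78→0 °C
Reagents that add atoms: N-phenylbis(trifluoromethanesulfonimide), O=S(=O)(N(c1ccccc1)S(=O)(=O)C(F)(F)F)C(F)(F)F
Why: The ketone can enolise only towards C8 because C11 is quaternary, and the potassium enolate is O-sulfonylated (enol triflate formation); the triflate masks the C7 carbonyl against the Grignard and borane steps that follow and is the handle for the later C6–C7 coupling.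

**Step 5**
Reactants: 11 tert-butyl ester triflate
Product: 12 2-[(1S,5S)-5-methyl-1-(prop-2-en-1-yl)-2-{[(trifluoromethyl)sulfonyl]oxy}cyclopent-2-en-1-yl]acetic acid
Conditions: CF3CO2H, CH2Cl2, 0→23 °C
Reagents that add atoms: none
Why: Acidolysis of the tert-butyl ester through the tert-butyl cation with loss of 2-methylpropene; enol triflates and the terminal olefin are stable to trifluoroacetic acid at this temperature.

**Step 6**
Reactants: 12 carboxylic acid triflate
Product: 14 N-methoxy-N-methyl-2-[(1S,5S)-5-methyl-1-(prop-2-en-1-yl)-2-{[(trifluoromethyl)sulfonyl]oxy}cyclopent-2-en-1-yl]acetamide, via acyl imidazolide 13 (not isolated)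
Conditions: 1,1'-carbonyldiimidazole, CH2Cl2, 23 °C; then MeNH(OMe)·HCl, 23 °C
Reagents that add atoms: N,O-dimethylhydroxylamine hydrochloride, CNOC.Cl
Why: Activation of the acid as the acyl imidazolide and aminolysis (Weinreb amide synthesis); the neutral conditions leave the enol triflate untouched.

**Step 7**
Reactants: 14 Weinreb amide triflate; 15 isopropenylmagnesium bromide
Product: 16 (4S,5S)-4-methyl-5-(3-methyl-2-oxobut-3-en-1-yl)-5-(prop-2-en-1-yl)cyclopent-1-en-1-yl trifluoromethanesulfonate
Conditions: 15 (2.5 equiv), THF, −20→0 °C; then cold aq. NH4Cl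
Reagents that add atoms: none
Why: Weinreb ketone synthesis: the five-membered magnesium chelate stops the addition at the ketone stage and forms C14–C15. Alkenyl triflates do not react with Grignard reagents without a transition-metal catalyst, and the acidic quench removes the liberated amine before it can add to the enone.

**Step 8**
Reactants: 16 isopropenyl ketone triflate
Product: 17 (10S,11S)-10,14-dimethyl-15-oxospiro[4.5]deca-7,13-dien-7-yl trifluoromethanesulfonate
Conditions: (H2IMes)(PCy3)Cl2Ru=CHPh (second-generation Grubbs catalyst, 5 mol %), CH2Cl2, 40 °C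
Reagents that add atoms: none
Why: Ring-closing metathesis between the allyl group and the isopropenyl ketone closes the six-membered ring as the trisubstituted C13=C14 enone with loss of ethene; the electron-poor, trisubstituted enol triflate olefin does not take part.

**Step 9**
Reactants: 17 spiro enone triflate
Product: 18 (10S,11S,15S)-15-hydroxy-10,14-dimethylspiro[4.5]deca-7,13-dien-7-yl trifluoromethanesulfonate
Conditions: (R)-2-methyl-CBS-oxazaborolidine (20 mol %), BH3·SMe2, THF, −30 °C; then MeOH
Reagents that add atoms: none
Why: Corey–Bakshi–Shibata reduction of an α-substituted cyclohexenone: with the α-methylalkenyl carbon C14 as the large and the C16 methylene as the small group, the (R)-catalyst should deliver hydride to the face that gives the 15S carbinol (oxygen on the C7 side). The centre is set by the catalyst and not by the remote spiro carbon, and the catalyst-bound borane reduces 1,2.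

**Step 10**
Reactants: 18 (15S)-hydroxy triflate; 19 tributyl(1-ethoxyethenyl)stannane
Product: 21 1-[(10S,11S,15S)-15-hydroxy-10,14-dimethylspiro[4.5]deca-7,13-dien-7-yl]ethan-1-one, via ethoxydiene 20 (not isolated)
Conditions: 19, Pd(PPh3)4 (5 mol %), LiCl, THF, 65 °C; then 1 M aq. HCl, THF, 23 °C
Reagents that add atoms: water, O
Why: Stille coupling of the alkenyl triflate with an acyl-anion equivalent forms C6–C7, and mild acid hydrolysis of the enol ether releases the methyl enone. The coupling is run on the free allylic alcohol because an allylic ester could ionise on zerovalent palladium.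

**Step 11**
Reactants: 21 hydroxy methyl enone; 22 3-phenylpropanoyl chloride
Product: 23 (10S,11S,15S)-7-acetyl-10,14-dimethylspiro[4.5]deca-7,13-dien-15-yl 3-phenylpropanoate
Conditions: 22, Et3N, DMAP (cat.), CH2Cl2, 0 °C
Reagents that add atoms: none
Why: DMAP-catalysed O-acylation of the secondary allylic alcohol with retention at C15; the final ester is put on now so that C15 offers no free hydroxyl to the hydrogenation catalyst of step 13.

**Step 12**
Reactants: 23 ester methyl enone
Product: 24 (10S,11S,15S)-7-[(1R)-1-hydroxyethyl]-10,14-dimethylspiro[4.5]deca-7,13-dien-15-yl 3-phenylpropanoate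
Conditions: (S)-2-methyl-CBS-oxazaborolidine (20 mol %), BH3·SMe2, THF, −30 °C; then MeOH
Reagents that add atoms: none
Why: Corey–Bakshi–Shibata reduction of an alkenyl methyl ketone (alkenyl large, methyl small), which with the (S)-catalyst should give the 6R allylic alcohol under catalyst control; the ester and the two trisubstituted olefins are not attacked by the catalyst-bound borane at this temperature.

**Step 13**
Reactants: 24 (6R)-allylic alcohol
Product: 25 (7S,10S,11S,15S)-7-[(1R)-1-hydroxyethyl]-10,14-dimethylspiro[4.5]dec-13-en-15-yl 3-phenylpropanoate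
Conditions: H2 (50 bar), [Rh(nbd)(dppb)]BF4 (10 mol %), CH2Cl2, 23 °C
Reagents that add atoms: none
Why: Hydroxyl-directed hydrogenation of an allylic alcohol: in the chelate the C6–H bond lies towards the quaternary C11 and the C6 methyl towards C8–H (least allylic 1,2-strain), which for the 6R carbinol places rhodium on the face syn to C16, so both hydrogens arrive there and C7–H ends cis to C16 and the C10 methyl. The cationic rhodium catalyst reduces only the olefin that can chelate through a free hydroxyl, so C13=C14 next to the acylated oxygen is left.

**Step 14**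
Reactants: 25 saturated (6R)-carbinol
Product: 26 (7S,10S,11S,15S)-7-acetyl-10,14-dimethylspiro[4.5]dec-13-en-15-yl 3-phenylpropanoate
Conditions: Dess–Martin periodinane, NaHCO3, CH2Cl2, 0→23 °C
Reagents that add atoms: none
Why: Oxidation of the secondary alcohol to the methyl ketone with a hypervalent iodine reagent under buffered, non-enolising conditions, so that the new C7 centre α to the ketone is not epimerised.

**Step 15**
Reactants: 26 methyl ketone
Product: 27 (7R,10S,11S,15S)-10,14-dimethyl-7-(prop-1-en-2-yl)spiro[4.5]dec-13-en-15-yl 3-phenylpropanoate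
Conditions: Zn, CH2Br2, TiCl4, THF/CH2Cl2, 0→23 °C
Reagents that add atoms: dibromomethane, BrCBr
Why: Lombardo methylenation: the non-basic titanium–zinc methylene reagent converts the hindered methyl ketone into the isopropenyl group without enolising C7 and does not attack the ester.

**Step 16**
Reactants: 27 isopropenyl compound
Product: 29 (7R,10S,11S,15S)-7-[(2S)-1-hydroxypropan-2-yl]-10,14-dimethylspiro[4.5]dec-13-en-15-yl 3-phenylpropanoate, via alkylborane 28 (not isolated)
Conditions: 9-BBN, THF, 0→50 °C; then NaBO3·4H2O, THF/H2O, 23 °C
Reagents that add atoms: sodium perborate, [Na+].[O-]OB=O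
Why: Anti-Markovnikov hydroboration–oxidation: 9-BBN adds to the 1,1-disubstituted olefin far faster than to trisubstituted C13=C14, and in the conformer with C7–H eclipsing the double bond it attacks the face away from the quaternary C11, which sets C6 as required, as is known for isopropenyl groups on a cyclopentane next to a quaternary carbon (20-methylene steroids). Perborate oxidises the C–B bond with retention and spares the ester.

**Step 17**
Reactants: 29 primary alcohol
Product: 30 (7R,10S,11S,15S)-10,14-dimethyl-7-[(2S)-1-oxopropan-2-yl]spiro[4.5]dec-13-en-15-yl 3-phenylpropanoate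
Conditions: Dess–Martin periodinane, NaHCO3, CH2Cl2, 0 °C
Reagents that add atoms: none
Why: Buffered hypervalent-iodine oxidation of the primary alcohol to the aldehyde; the non-basic conditions and immediate use avoid epimerisation at C6.

**Step 18**
Reactants: 30 aldehyde; 31 3-methylfuran-2(5H)-one
Product: 34 (7R,10S,11S,15S)-10,14-dimethyl-7-{(2S)-1-[(2Z)-4-methyl-5-oxofuran-2(5H)-ylidene]propan-2-yl}spiro[4.5]dec-13-en-15-yl 3-phenylpropanoate, via silyloxyfuran 32 (not isolated), via silyl aldol 33 (not isolated)
Conditions: 31, t-BuMe2SiOTf, Et3N, CH2Cl2, 0 °C; then 30, −78 °C; then DBU, −78→23 °C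
Reagents that add atoms: none
Why: Vinylogous Mukaiyama aldol addition of the 2-silyloxyfuran at its γ-carbon to the aldehyde forms C4–C5, and DBU then deprotonates C4 and expels silanolate (E1cB) to give the alkylidene butenolide. The Z isomer is thermodynamically preferred because it avoids allylic strain between C6 and C3–H, and C6 is no longer acidic once the aldehyde is consumed.

## Compound list

1 | cyclopent-2-en-1-one | O=C1CCC=C1 | starting material
2 | 2-iodocyclopent-2-en-1-one | O=C1CCC=C1I | intermediate
3 | tert-butyl bromoacetate | CC(C)(C)OC(=O)CBr | starting material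
4 | bromo(2-tert-butoxy-2-oxoethyl)zinc | CC(C)(C)OC(=O)C[Zn]Br | intermediate
5 | tert-butyl 2-(5-oxocyclopent-1-en-1-yl)acetate | O=C1CCC=C1CC(=O)OC(C)(C)C | intermediate
6 | methylmagnesium bromide | C[Mg]Br | starting material
7 | allyl iodide | C=CCI | starting material
8 | tert-butyl 2-[(5S)-2-(bromomagnesiooxy)-5-methylcyclopent-1-en-1-yl]acetate | C[C@H]1CCC(O[Mg]Br)=C1CC(=O)OC(C)(C)C | intermediate
9 | tert-butyl 2-[(1S,2S)-2-methyl-5-oxo-1-(prop-2-en-1-yl)cyclopentyl]acetate | O=C2CC[C@H](C)[C@@]2(CC(=O)OC(C)(C)C)CC=C | intermediate
10 | potassium (4S,5S)-5-(2-tert-butoxy-2-oxoethyl)-4-methyl-5-(prop-2-en-1-yl)cyclopent-1-en-1-olate | [K+].[O-]C1=CC[C@H](C)[C@@]1(CC(=O)OC(C)(C)C)CC=C | intermediate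
11 | tert-butyl 2-[(1S,5S)-5-methyl-1-(prop-2-en-1-yl)-2-{[(trifluoromethyl)sulfonyl]oxy}cyclopent-2-en-1-yl]acetate | FC(F)(F)S(=O)(=O)OC1=CC[C@H](C)[C@@]1(CC(=O)OC(C)(C)C)CC=C | intermediate
12 | 2-[(1S,5S)-5-methyl-1-(prop-2-en-1-yl)-2-{[(trifluoromethyl)sulfonyl]oxy}cyclopent-2-en-1-yl]acetic acid | FC(F)(F)S(=O)(=O)OC1=CC[C@H](C)[C@@]1(CC(=O)O)CC=C | intermediate
13 | acyl imidazolide of 12 (imidazol-1-yl in place of OH) | FC(F)(F)S(=O)(=O)OC1=CC[C@H](C)[C@@]1(CC(=O)n2ccnc2)CC=C | intermediate
14 | N-methoxy-N-methyl amide of 12 | FC(F)(F)S(=O)(=O)OC1=CC[C@H](C)[C@@]1(CC(=O)N(C)OC)CC=C | intermediate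
15 | isopropenylmagnesium bromide | CC(=C)[Mg]Br | starting material
16 | (4S,5S)-4-methyl-5-(3-methyl-2-oxobut-3-en-1-yl)-5-(prop-2-en-1-yl)cyclopent-1-en-1-yl trifluoromethanesulfonate | FC(F)(F)S(=O)(=O)OC1=CC[C@H](C)[C@@]1(CC(=O)C(C)=C)CC=C | intermediate
17 | (10S,11S)-10,14-dimethyl-15-oxospiro[4.5]deca-7,13-dien-7-yl trifluoromethanesulfonate | FC(F)(F)S(=O)(=O)OC1=CC[C@H](C)[C@@]12CC=C(C)C(=O)C2 | intermediate
18 | (10S,11S,15S)-15-hydroxy-10,14-dimethylspiro[4.5]deca-7,13-dien-7-yl trifluoromethanesulfonate | FC(F)(F)S(=O)(=O)OC1=CC[C@H](C)[C@@]12CC=C(C)[C@@H](O)C2 | intermediate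
19 | tributyl(1-ethoxyethenyl)stannane | CCCC[Sn](CCCC)(CCCC)C(=C)OCC | starting material
20 | (10S,11S,15S)-7-(1-ethoxyethenyl)-10,14-dimethylspiro[4.5]deca-7,13-dien-15-ol | CCOC(=C)C1=CC[C@H](C)[C@@]12CC=C(C)[C@@H](O)C2 | intermediate
21 | 1-[(10S,11S,15S)-15-hydroxy-10,14-dimethylspiro[4.5]deca-7,13-dien-7-yl]ethan-1-one | CC(=O)C1=CC[C@H](C)[C@@]12CC=C(C)[C@@H](O)C2 | intermediate
22 | 3-phenylpropanoyl chloride | O=C(Cl)CCc1ccccc1 | starting material
23 | (10S,11S,15S)-7-acetyl-10,14-dimethylspiro[4.5]deca-7,13-dien-15-yl 3-phenylpropanoate | CC(=O)C1=CC[C@H](C)[C@@]12CC=C(C)[C@@H](OC(=O)CCc3ccccc3)C2 | intermediate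
24 | (10S,11S,15S)-7-[(1R)-1-hydroxyethyl]-10,14-dimethylspiro[4.5]deca-7,13-dien-15-yl 3-phenylpropanoate | C[C@@H](O)C1=CC[C@H](C)[C@@]12CC=C(C)[C@@H](OC(=O)CCc3ccccc3)C2 | intermediate
25 | (7S,10S,11S,15S)-7-[(1R)-1-hydroxyethyl]-10,14-dimethylspiro[4.5]dec-13-en-15-yl 3-phenylpropanoate | C[C@@H](O)[C@H]1CC[C@H](C)[C@@]12CC=C(C)[C@@H](OC(=O)CCc3ccccc3)C2 | intermediate
26 | (7S,10S,11S,15S)-7-acetyl-10,14-dimethylspiro[4.5]dec-13-en-15-yl 3-phenylpropanoate | CC(=O)[C@H]1CC[C@H](C)[C@@]12CC=C(C)[C@@H](OC(=O)CCc3ccccc3)C2 | intermediate
27 | (7R,10S,11S,15S)-10,14-dimethyl-7-(prop-1-en-2-yl)spiro[4.5]dec-13-en-15-yl 3-phenylpropanoate | CC(=C)[C@H]1CC[C@H](C)[C@@]12CC=C(C)[C@@H](OC(=O)CCc3ccccc3)C2 | intermediate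
28 | B-alkyl-9-borabicyclo[3.3.1]nonane from 27 (boron on C5, C6 configured as in 29) | C(B1C2CCCC1CCC2)[C@@H](C)[C@H]3CC[C@H](C)[C@@]34CC=C(C)[C@@H](OC(=O)CCc5ccccc5)C4 | intermediate
29 | (7R,10S,11S,15S)-7-[(2S)-1-hydroxypropan-2-yl]-10,14-dimethylspiro[4.5]dec-13-en-15-yl 3-phenylpropanoate | OC[C@@H](C)[C@H]1CC[C@H](C)[C@@]12CC=C(C)[C@@H](OC(=O)CCc3ccccc3)C2 | intermediate
30 | (7R,10S,11S,15S)-10,14-dimethyl-7-[(2S)-1-oxopropan-2-yl]spiro[4.5]dec-13-en-15-yl 3-phenylpropanoate | O=C[C@@H](C)[C@H]1CC[C@H](C)[C@@]12CC=C(C)[C@@H](OC(=O)CCc3ccccc3)C2 | intermediate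
31 | 3-methylfuran-2(5H)-one | CC1=CCOC1=O | starting material
32 | tert-butyldimethyl[(3-methylfuran-2-yl)oxy]silane | Cc1ccoc1O[Si](C)(C)C(C)(C)C | intermediate
33 | C5 tert-butyldimethylsilyl ether of the C4–C5 aldol adduct of 30 and 32 (mixture at C4 and C5) | CC1=CC(OC1=O)C(O[Si](C)(C)C(C)(C)C)[C@@H](C)[C@H]2CC[C@H](C)[C@@]23CC=C(C)[C@@H](OC(=O)CCc4ccccc4)C3 | intermediate
34 | (7R,10S,11S,15S)-10,14-dimethyl-7-{(2S)-1-[(2Z)-4-methyl-5-oxofuran-2(5H)-ylidene]propan-2-yl}spiro[4.5]dec-13-en-15-yl 3-phenylpropanoate (CNP0260277.1) | CC1=C/C(=C/[C@@H](C)[C@H]2CC[C@H](C)[C@@]23CC=C(C)[C@@H](OC(=O)CCc2ccccc2)C3)OC1=O | target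

## Step count and least certain steps

Total: 18 steps. Longest linear sequence: 18 steps (1 to 34; the route is fully linear).

**Step 3 (key step).** Most likely to fail: trapping of the magnesium enolate, through O-allylation or slow C-allylation of the hindered tetrasubstituted enolate with equilibration towards C8. Before that, enantioselectivity may erode because methyl is the least reactive Grignard group and the C16 methylene of 5 can be deprotonated in competition. Fallback: from 5, the conjugate addition is run in the same way and the enolate 8 is quenched with allyl chloroformate to give tert-butyl 2-[(5S)-5-methyl-2-{[(prop-2-en-1-yloxy)carbonyl]oxy}cyclopent-1-en-1-yl]acetate F1. Pd(PPh3)4 in THF then brings about decarboxylative Tsuji allylation, in which the π-allylpalladium–enolate pair forms C11–C12 anti to the methyl group, and the route is rejoined at 9.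

**Step 13.** Most likely to fail: facial selectivity. The directing conformer puts rhodium on the more crowded ring face, so turnover may be slow and the uncomplexed pathway from the open face, or isomerisation of the allylic alcohol, may compete. Fallback: from 23, conjugate reduction with [(Ph3P)CuH]6 gives the methyl ketone as a mixture of 26 and its C7 epimer (7R,10S,11S,15S)-7-acetyl-10,14-dimethylspiro[4.5]dec-13-en-15-yl 3-phenylpropanoate F2. Equilibration through the enol with DBU in toluene, separation and recycling of F2 lead to 26 and bypass steps 12 to 14; control at C7 changes from kinetic, hydroxyl-directed delivery to thermodynamic.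

**Step 16.** Most likely to fail: 1,2-induction from C7 may give poor face selectivity at the isopropenyl group, because C11 carries two CH2 arms where the steroid model has one methyl. Fallback: from 26, Wittig reaction with Ph3P=CHOMe (from the phosphonium chloride and KN(SiMe3)2) gives the enol ether (7S,10S,11S,15S)-7-(1-methoxyprop-1-en-2-yl)-10,14-dimethylspiro[4.5]dec-13-en-15-yl 3-phenylpropanoate F3. Hydrolysis with aqueous oxalic acid gives 30 together with its C6 epimer (7R,10S,11S,15S)-10,14-dimethyl-7-[(2R)-1-oxopropan-2-yl]spiro[4.5]dec-13-en-15-yl 3-phenylpropanoate F4; they are separated, F4 is re-equilibrated through its enol with DBU and recycled, and the route is rejoined at 30.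

**Step 9.** Most likely to fail: catalyst control. The C16 methylene next to the spiro carbon is a rather large "small" group, and the spiro centre may impose its own facial bias. Fallback: from 17, Luche reduction (NaBH4, CeCl3·7H2O, MeOH) gives the substrate-controlled mixture. 18 is carried on; the 15R epimer (10S,11S,15R)-15-hydroxy-10,14-dimethylspiro[4.5]deca-7,13-dien-7-yl trifluoromethanesulfonate F5 is inverted by Mitsunobu esterification with 4-nitrobenzoic acid (PPh3, DIAD) to the 15S 4-nitrobenzoate (10S,11S,15S)-10,14-dimethyl-7-{[(trifluoromethyl)sulfonyl]oxy}spiro[4.5]deca-7,13-dien-15-yl 4-nitrobenzoate F6, whose methanolysis (K2CO3, MeOH, 0 °C) returns 18.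

**Step 2.** Most likely to fail: the zinc enolate may add 1,2 to the enone carbonyl or reduce the C–I bond faster than it transmetalates, and the product may isomerise to the exocyclic enone. Fallback: from 3, Stork enamine alkylation of 1-(cyclopent-1-en-1-yl)pyrrolidine and hydrolysis give tert-butyl 2-(2-oxocyclopentyl)acetate F7. Me3SiCl, NaI and Et3N give the more substituted silyl enol ether tert-butyl 2-{2-[(trimethylsilyl)oxy]cyclopent-1-en-1-yl}acetate F8, and Saegusa–Ito oxidation with Pd(OAc)2 introduces the ring double bond and rejoins the route at 5.

**Step 18.** Most likely to fail: C6 of the α-branched aldehyde may epimerise while amine and silyl triflate are present, retro-aldol cleavage may compete during the elimination, and the E/Z ratio may be incomplete. Fallback: from 31, radical bromination with N-bromosuccinimide gives 5-bromo-3-methylfuran-2(5H)-one F9, and PPh3 gives (4-methyl-5-oxo-2,5-dihydrofuran-2-yl)triphenylphosphonium bromide F10. Wittig olefination of 30 with the stabilised ylide formed from F10 and Et3N gives 34 directly, any E isomer being equilibrated to Z with a trace of I2 in light.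

## Further compounds

F1 | step 3 | tert-butyl 2-[(5S)-5-methyl-2-{[(prop-2-en-1-yloxy)carbonyl]oxy}cyclopent-1-en-1-yl]acetate | C[C@H]1CCC(OC(=O)OCC=C)=C1CC(=O)OC(C)(C)C
F2 | step 13 | (7R,10S,11S,15S)-7-acetyl-10,14-dimethylspiro[4.5]dec-13-en-15-yl 3-phenylpropanoate (C7 epimer of 26) | CC(=O)[C@@H]1CC[C@H](C)[C@@]12CC=C(C)[C@@H](OC(=O)CCc3ccccc3)C2
F3 | step 16 | (7S,10S,11S,15S)-7-(1-methoxyprop-1-en-2-yl)-10,14-dimethylspiro[4.5]dec-13-en-15-yl 3-phenylpropanoate (E/Z mixture) | COC=C(C)[C@H]1CC[C@H](C)[C@@]12CC=C(C)[C@@H](OC(=O)CCc3ccccc3)C2
F4 | step 16 | (7R,10S,11S,15S)-10,14-dimethyl-7-[(2R)-1-oxopropan-2-yl]spiro[4.5]dec-13-en-15-yl 3-phenylpropanoate (C6 epimer of 30) | O=C[C@H](C)[C@H]1CC[C@H](C)[C@@]12CC=C(C)[C@@H](OC(=O)CCc3ccccc3)C2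
F5 | step 9 | (10S,11S,15R)-15-hydroxy-10,14-dimethylspiro[4.5]deca-7,13-dien-7-yl trifluoromethanesulfonate | FC(F)(F)S(=O)(=O)OC1=CC[C@H](C)[C@@]12CC=C(C)[C@H](O)C2
F6 | step 9 | (10S,11S,15S)-10,14-dimethyl-7-{[(trifluoromethyl)sulfonyl]oxy}spiro[4.5]deca-7,13-dien-15-yl 4-nitrobenzoate | FC(F)(F)S(=O)(=O)OC1=CC[C@H](C)[C@@]12CC=C(C)[C@@H](OC(=O)c3ccc(cc3)[N+](=O)[O-])C2
F7 | step 2 | tert-butyl 2-(2-oxocyclopentyl)acetate (racemic) | O=C1CCCC1CC(=O)OC(C)(C)C
F8 | step 2 | tert-butyl 2-{2-[(trimethylsilyl)oxy]cyclopent-1-en-1-yl}acetate | C[Si](C)(C)OC1=C(CC(=O)OC(C)(C)C)CCC1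
F9 | step 18 | 5-bromo-3-methylfuran-2(5H)-one | CC1=CC(Br)OC1=O
F10 | step 18 | (4-methyl-5-oxo-2,5-dihydrofuran-2-yl)triphenylphosphonium bromide | CC1=CC(OC1=O)[P+](c2ccccc2)(c3ccccc3)c4ccccc4.[Br-]
A1 | alternative 1 | 3-[(2S,3R)-1-(tert-butyldimethylsilyloxy)-2-methylhept-6-en-3-yl]cyclohex-2-en-1-one | CC(C)(C)[Si](C)(C)OC[C@@H](C)[C@@H](CCC=C)C1=CC(=O)CCC1
A2 | alternative 1 | 1-[1-(tert-butyldimethylsilyloxy)propan-2-yl]-4-methylspiro[4.5]decan-7-one (C6, C7, C10, C11 as in the target) | CC(C)(C)[Si](C)(C)OC[C@@H](C)[C@H]2CC[C@H](C)[C@@]23CCCC(=O)C3
A3 | alternative 2 | 2-[(1S,2S)-1-[(2Z)-3-iodobut-2-en-1-yl]-2-methyl-5-oxocyclopentyl]acetaldehyde | O=C1CC[C@H](C)[C@@]1(CC=O)C/C=C(/C)I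
A4 | alternative 2 | 7-hydroxy-4,8-dimethylspiro[4.5]dec-8-en-1-one (C10, C11, C15 as in the target) | O=C2CC[C@H](C)[C@@]23CC=C(C)[C@@H](O)C3
A5 | alternative 3 | methyl (2E,6S)-6-(3-oxocyclohex-1-en-1-yl)hept-2-enoate | COC(=O)/C=C/CC[C@H](C)C1=CC(=O)CCC1
A6 | alternative 3 | methyl 2-(4-methyl-7-oxospiro[4.5]decan-1-yl)acetate (C7, C10, C11 as in the target) | COC(=O)C[C@H]2CC[C@H](C)[C@@]23CCCC(=O)C3
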